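The homoadamantane cage is cut at two bonds: C7–C10 (C7 = methine of the bicyclo[3.3.1]nonanetrione, C10 = CH2 of the ethano bridge C7–C10–C11–C3) and C1–C8. This leads back to a monocyclic benzoyl trione (ring A) whose C3 is spiro-fused to the finished cyclopentane carrying an iodomethyl group (C10) on C11, and whose C5 bears geranyl and prenyl. The key step exploits the syn-1,3 relationship of the C11 arm and the C5 prenyl group across ring A: a C10 radical closes the seven-membered ring onto C7, and the resulting C8 radical, oxidised to the cation, is trapped by enol carbon C1 to close ring B. C3 and C11 stem from a catalytic asymmetric Claisen rearrangement.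

Key step: step 10

Remarks:
- Core numbering: C1 benzoyl-bearing bridgehead; C2, C4, C9 ketone carbons; C3 quaternary carbon between C2 and C4; C5 geranyl-bearing bridgehead; C6 CH2; C7 CH; C8 CMe2; ethano bridge C7–C10H2–C11H–C3; cyclopentane C3–C11–C12(Me2)–C13H(CMe2OH)–C14H2.
- Compounds 1, 4, 5 and 12 are commercial.
- Assumption: the (S,S)-ligand in step 6 is taken to deliver enantiomer 9; if the sense of induction is opposite, the (R,R)-ligand is used.

Step 1
Reactants: 1 prenol (3-methylbut-2-en-1-ol)
Product: 2 prenyl TBS ether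
Conditions: TBSCl, imidazole, DMF, 0 °C to rt
Reagents that add atoms: tert-butyldimethylsilyl chloride, CC(C)(C)[Si](C)(C)Cl
Why: Routine silylation of a primary allylic alcohol; no stereocentre is formed.

Step 2
Reactants: 2 prenyl TBS ether
Product: 3 (E)-4-[(tert-butyldimethylsilyl)oxy]-2-methylbut-2-en-1-ol
Conditions: SeO2 (cat.), t-BuOOH, salicylic acid (cat.), CH2Cl2, rt
Reagents that add atoms: tert-butyl hydroperoxide, CC(C)(C)OO
Why: Riley allylic oxidation (ene reaction then [2,3]-shift) should oxidise the methyl group trans to the CH2OTBS chain, giving the (E)-olefin that the later chair Claisen transition state needs.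

Step 3
Reactants: 4 2,4,6-trihydroxybenzophenone; 5 prenyl bromide
Product: 6 clusiaphenone B (3,5-diprenyl-2,4,6-trihydroxybenzophenone)
Conditions: 5 (2.1 equiv), aq. KOH, 0 °C
Reagents that add atoms: none
Why: Double C-alkylation of the phloroglucinol phenoxide in water should occur at the two free ring carbons, the only nucleophilic carbon sites.

Step 4
Reactants: 6 clusiaphenone B
Product: 7 4,6-bis-O-TBS ether of clusiaphenone B (2-OH free)
Conditions: TBSCl (2.1 equiv), imidazole, DMAP (cat.), DMF, 0 °C to rt
Reagents that add atoms: tert-butyldimethylsilyl chloride, CC(C)(C)[Si](C)(C)Cl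
Why: Silylation should take the para hydroxyl and one of the two equivalent ortho hydroxyls, leaving the one that is hydrogen-bonded to the benzoyl carbonyl.

Step 5
Reactants: 7 bis-silyl ether; 3 (E)-allylic alcohol
Product: 8 aryl (E)-allyl ether at O2 (ortho to benzoyl, next to the C3 prenyl group)
Conditions: PPh3, DIAD, THF, 0 °C to rt
Reagents that add atoms: none
Why: Mitsunobu etherification of the single free phenol with the primary allylic alcohol should give O-alkylation with the (E)-olefin intact.

Step 6
Reactants: 8 aryl allyl ether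
Product: 9 (6S)-2-benzoyl-3,5-bis(TBSO)-6-[(2S)-1-(TBSO)-3-methylbut-3-en-2-yl]-4,6-diprenylcyclohexa-2,4-dien-1-one
Conditions: Cu(OTf)2 (10 mol %), 2,2'-isopropylidenebis[(4S)-4-tert-butyl-2-oxazoline] (11 mol %), 4 Å MS, CH2Cl2, rt
Reagents that add atoms: none
Why: Two-point binding of the chiral copper bis(oxazoline) Lewis acid to the ether oxygen and the benzoyl carbonyl should trigger a dearomative aromatic Claisen rearrangement to the prenyl-bearing ortho carbon through a chair transition state with CH2OTBS equatorial, so the C3/C11 relative configuration follows from the (E)-olefin and the absolute sense from the ligand.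

Step 7
Reactants: 9 Claisen dienone
Product: 11 tris-silylated spiro tertiary alcohol (C13 CMe2OH trans to the C11 CH2OTBS arm), via tertiary hydroperoxide 10 (not isolated)
Conditions: Co(acac)2 (20 mol %), PhSiH3 (1.5 equiv), air (1 atm), THF, 0 °C to rt; then PPh3
Reagents that add atoms: dioxygen, O=O
Why: Under Mukaiyama hydration conditions, hydrogen-atom transfer to the 1,1-disubstituted isopropenyl group (faster than to the trisubstituted olefins) should give the tertiary C12 radical, which closes 5-exo-trig onto the C3 prenyl olefin through a chair-like transition state with CH2OTBS pseudo-equatorial (C13 trans to that arm), and O2 capture followed by PPh3 reduction gives the alcohol.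

Step 8
Reactants: 11 spiro tertiary alcohol; 12 geranyl bromide
Product: 14 C5-geranylated spiro diol (prenyl cis to C11), via desilylated spiro triol 13 (not isolated)
Conditions: TBAF (3.3 equiv, 1 M in THF), 0 °C, argon; then 12 (1.1 equiv), 0 °C to rt
Reagents that add atoms: none
Why: Fluoride should cleave all three silyl ethers, and the tetrabutylammonium enolate should be C-alkylated at C5 from the ring-A face opposite C11 and its CH2OH arm, which places prenyl cis to C11.

Step 9
Reactants: 14 spiro diol
Product: 15 primary iodide (C10–I)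
Conditions: I2, PPh3, imidazole, CH2Cl2, 0 °C to rt
Reagents that add atoms: iodine, II
Why: Appel iodination should convert only the primary alcohol (drained from any lactol with the C4 ketone), since the tertiary alcohol and the hydrogen-bonded enol do not react at this temperature.

Step 10
Reactants: 15 primary iodide
Product: 16 target CNP0164095.1
Conditions: fac-Ir(ppy)3 (2 mol %), NaHCO3, HFIP/MeCN (1:1), blue LEDs (450 nm), rt, argon; then HCO2H, rt
Reagents that add atoms: none
Why: Proposed new method: excited fac-Ir(ppy)3 reduces the C10–I bond to the primary C10 radical, which adds to C7 of the C5 prenyl group in a 7-exo-trig closure of the cycloheptane C3–C11–C10–C7–C6–C5–C4; the tertiary C8 radical is oxidised by the tetravalent iridium species to the C8 cation, which C-alkylates enol carbon C1 and closes six-membered ring B (enol double bond exocyclic) between two quaternary carbons. The closest known reaction types are photoredox radical–polar crossover carbofunctionalisation of alkenes and the acid-mediated cationic cyclisation used for bicyclo[3.3.1]nonane acylphloroglucinol cores. The step exploits the syn-1,3 placement of the C11 arm and the C5 prenyl group on ring A, which holds C10 next to C7 and should let the normally slow 7-exo mode compete with 1,6-hydrogen transfer; the gem-dimethyl terminus directs attack to C7 over 8-endo attack at C8. C7 is fixed because only the epimer whose C8 cation lies over ring A can reach C1, and C1 follows from the cage (C8 arrives on the face carrying C6). Prenyl rather than geranyl is the acceptor because geranyl sits on the opposite face of ring A (step 8). The formic acid finish should re-ionise any O-alkylated enol ether, olefin isomer or C7 epimer (via the 7(8)-olefin) so that material drains to the C-alkylated cage.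

Compound list

1 | prenol (3-methylbut-2-en-1-ol) | CC(C)=CCO | starting material
2 | prenyl TBS ether, tert-butyldimethyl[(3-methylbut-2-en-1-yl)oxy]silane | CC(C)=CCO[Si](C)(C)C(C)(C)C | intermediate
3 | (E)-4-[(tert-butyldimethylsilyl)oxy]-2-methylbut-2-en-1-ol | OC/C(C)=C/CO[Si](C)(C)C(C)(C)C | intermediate
4 | 2,4,6-trihydroxybenzophenone | O=C(c1ccccc1)c1c(O)cc(O)cc1O | starting material
5 | prenyl bromide (1-bromo-3-methylbut-2-ene) | CC(C)=CCBr | starting material
6 | clusiaphenone B, [2,4,6-trihydroxy-3,5-bis(3-methylbut-2-en-1-yl)phenyl](phenyl)methanone | CC(C)=CCc1c(O)c(CC=C(C)C)c(O)c(C(=O)c2ccccc2)c1O | intermediate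
7 | [2-hydroxy-4,6-bis(tert-butyldimethylsilyloxy)-3,5-bis(3-methylbut-2-en-1-yl)phenyl](phenyl)methanone | CC(C)=CCc1c(O[Si](C)(C)C(C)(C)C)c(CC=C(C)C)c(O)c(C(=O)c2ccccc2)c1O[Si](C)(C)C(C)(C)C | intermediate
8 | aryl allyl ether: 7 with the 2-OH etherified by the (E)-4-(TBSO)-2-methylbut-2-en-1-yl group | CC(C)=CCc1c(O[Si](C)(C)C(C)(C)C)c(CC=C(C)C)c(OC/C(C)=C/CO[Si](C)(C)C(C)(C)C)c(C(=O)c2ccccc2)c1O[Si](C)(C)C(C)(C)C | intermediate
9 | (6S)-2-benzoyl-3,5-bis(TBSO)-6-[(2S)-1-(TBSO)-3-methylbut-3-en-2-yl]-4,6-bis(3-methylbut-2-en-1-yl)cyclohexa-2,4-dien-1-one | O=C1C(C(=O)c2ccccc2)=C(O[Si](C)(C)C(C)(C)C)C(CC=C(C)C)=C(O[Si](C)(C)C(C)(C)C)[C@]1(CC=C(C)C)[C@@H](CO[Si](C)(C)C(C)(C)C)C(C)=C | intermediate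
10 | tertiary hydroperoxide of 11 (C13 bears CMe2OOH) | O=C1C(C(=O)c2ccccc2)=C(O[Si](C)(C)C(C)(C)C)C(CC=C(C)C)=C(O[Si](C)(C)C(C)(C)C)[C@@]13C[C@@H](C(C)(C)OO)C(C)(C)[C@@H]3CO[Si](C)(C)C(C)(C)C | intermediate (not isolated)
11 | 9-benzoyl-6,8-bis(TBSO)-1-(TBSO-methyl)-3-(2-hydroxypropan-2-yl)-2,2-dimethyl-7-prenylspiro[4.5]deca-6,8-dien-10-one; CH2OTBS on C1 trans to the C3 substituent and on the cyclopentane face of ring carbon C6 (core C4) | O=C1C(C(=O)c2ccccc2)=C(O[Si](C)(C)C(C)(C)C)C(CC=C(C)C)=C(O[Si](C)(C)C(C)(C)C)[C@@]13C[C@@H](C(C)(C)O)C(C)(C)[C@@H]3CO[Si](C)(C)C(C)(C)C | intermediate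
12 | geranyl bromide, (E)-1-bromo-3,7-dimethylocta-2,6-diene | CC(C)=CCC/C(C)=C/CBr | starting material
13 | desilylated spiro triol: 11 with all three TBS groups removed (enol form shown) | O=C1C(C(=O)c2ccccc2)=C(O)C(CC=C(C)C)=C(O)[C@@]13C[C@@H](C(C)(C)O)C(C)(C)[C@@H]3CO | intermediate (not isolated)
14 | 9-benzoyl-7-[(E)-geranyl]-10-hydroxy-1-(hydroxymethyl)-3-(2-hydroxypropan-2-yl)-2,2-dimethyl-7-prenylspiro[4.5]dec-9-ene-6,8-dione; prenyl cis and geranyl trans to cyclopentane carbon C1 (core C11), other centres as in 11 | CC(C)=CCC/C(C)=C/C[C@@]1(CC=C(C)C)C(=O)[C@@]2(C[C@@H](C(C)(C)O)C(C)(C)[C@@H]2CO)C(O)=C(C(=O)c3ccccc3)C1=O | intermediate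
15 | primary iodide: 14 with CH2OH replaced by CH2I, configuration unchanged | CC(C)=CCC/C(C)=C/C[C@@]1(CC=C(C)C)C(=O)[C@@]2(C[C@@H](C(C)(C)O)C(C)(C)[C@@H]2CI)C(O)=C(C(=O)c3ccccc3)C1=O | intermediate
16 | CNP0164095.1, homoadamantane acylphloroglucinol with fused cyclopentane | CC(C)=CCC/C(C)=C/C[C@@]12C[C@H]3C[C@H]4C(C)(C)[C@H](C(C)(C)O)C[C@]4(C1=O)C(=O)[C@@](C(=O)c1ccccc1)(C2=O)C3(C)C | target

Total step count: 10. Longest linear sequence: 8 steps (steps 3–10 from 4; equally steps 1, 2 and 5–10 from 1).

Steps most likely to fail

1. Step 10 (Proposed new method). Addition of the nucleophilic primary C10 radical to the electron-rich trisubstituted olefin may be too slow, so that premature reduction or 1,6-hydrogen transfer from C6 takes over. Cation capture may also stop at enol oxygen or at proton loss, and the acid finish may ionise the tertiary alcohol.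

2. Step 7. Oxygen may capture the C12 radical before the 5-exo closure (plain hydration of the isopropenyl group), or hydrogen-atom transfer may spread to the trisubstituted olefins. Fallback: setting out from 9, an oxygen-free cobalt-salen MHAT cycloisomerisation (chloro[N,N'-bis(3,5-di-tert-butylsalicylidene)cyclohexane-1,2-diaminato]cobalt, Co(salen)Cl, cat.; PhSiH3 cat.; benzene, rt) separates ring closure from oxygenation and would give the cycloisomerised isopropenyl spirocycle F1. Mukaiyama hydration of its new 1,1-disubstituted olefin (Co(acac)2, PhSiH3, O2, THF; then PPh3) returns to 11.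

3. Step 6. The catalyst may discriminate the faces poorly, or the Lewis acid may ionise the allyl ether, with loss of [3,3] fidelity. Fallback: setting out from 8, thermal Claisen rearrangement (toluene, 110 °C) would give 9 as the racemate, that is 9 together with its enantiomer ent-9 F2. Preparative HPLC on a chiral stationary phase (cellulose tris(3,5-dimethylphenylcarbamate)) separates them, and the route resumes at 9.

Further compounds

F1 | step 7 | cycloisomerised isopropenyl spirocycle (11 with C(Me)=CH2 in place of CMe2OH on C13) | O=C1C(C(=O)c2ccccc2)=C(O[Si](C)(C)C(C)(C)C)C(CC=C(C)C)=C(O[Si](C)(C)C(C)(C)C)[C@@]13C[C@@H](C(C)=C)C(C)(C)[C@@H]3CO[Si](C)(C)C(C)(C)C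
F2 | step 6 | ent-9, the (6R,2'R) enantiomer of 9 | O=C1C(C(=O)c2ccccc2)=C(O[Si](C)(C)C(C)(C)C)C(CC=C(C)C)=C(O[Si](C)(C)C(C)(C)C)[C@@]1(CC=C(C)C)[C@H](CO[Si](C)(C)C(C)(C)C)C(C)=C
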